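Whether to charge Thursday's flask with more reagent than Wednesday's comes down to one number: the chain length, the count of chain turns made per started chain.

in all of them: starting material 20 mM
- east: reagent 60 mM; protic impurity 2 mM; initiator 0.60 mM; run made earlier
- north-west: reagent 60 mM; protic impurity 2 mM; initiator 0.80 mM; run made earlier
- Wednesday's: reagent 60.0 mM; protic impurity 2.00 mM; initiator 0.40 mM; time 25 min
- Thursday's: reagent 90.0 mM; protic impurity 2.00 mM; initiator 0.40 mM; time 25 min

| run | time / min | starting material / % | target / % |
|---|---|---|---|
| east | 0.833 | 89.2 | 2.0 |
| east | 1.50 | 84.9 | 3.1 |
| east | 2.50 | 80.1 | 5.5 |
| east | 3.00 | 77.6 | 6.1 |
| east | 4.00 | 73.9 | 6.7 |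
| east | 5.00 | 69.2 | 7.4 |
| north-west | 0.333 | 94.1 | 1.0 |
| north-west | 1.00 | 86.8 | 4.0 |
| north-west | 2.00 | 79.5 | 5.5 |
| north-west | 2.50 | 76.4 | 7.1 |
| north-west | 4.00 | 68.2 | 9.8 |
| north-west | 5.00 | 63.7 | 10.2 |

(readings scatter by 0.5 percentage points)

* part of the starting material that has reacted at the end, Wednesday's
* part of the starting material that has reacted at the end, Thursday's
* what raising the concentration of reagent from its lowest to its highest value here does to the part of the starting material that has reacted (changes below 5 percentage points count as none) (it rises / it falls / no change)

- in percentages every species weighs as the starting material in it: one ended chains or side product counts as two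
- for by-product the idle adduct is counted in
- what may be going on: initiator -> 2 initiating radical; starting material + initiating radical -> capped initiator + first chain carrier; reagent + first chain carrier -> target + second chain carrier; starting material + second chain carrier -> by-product + first chain carrier; first chain carrier -> ended carrier; 2 first chain carrier -> ended chains; reagent + by-product <-> idle adduct; starting material + protic impurity -> quenched substrate; starting material + target -> side product

We keep the books in mM. Protic impurity takes its own amount of starting material, each initiating radical caps one, each turn takes one and gives one target, and each target lost to side product takes one more. So lost starting material plus standing target, less impurity, equals the capped amount times (1 + 2ν). The forecast's initiator decay of 0.14 per minute means a fraction 0.5 of the initiator has split by 5.00 min, which makes the capped amount numerically the initiator charge. The last readings then give ν = 4.20 in the east run and 4.06 in the north-west run, so initiator barely moves it. We carry their mean, the chain length ν = 4.13.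

Once initiator is spent and target has gone to side product, the lost fraction reaches a ceiling, ([protic impurity] + 2[initiator](1 + 2ν))/[starting material]. For Wednesday's flask that is 47.0%.

One of us argues that Thursday's flask changes nothing. Its turns need 3.30 mM of reagent, far less than the 60.0 mM already charged in Wednesday's, so reagent is not the limiting reagent, and the ceiling stays put.

The other, who made the forecast, answers that excess is beside the point. Since ν ignores initiator, the carrier ends at a first-order rate, while its trapping is pseudo-first-order in [reagent]. So ν scales to 6.20 on Thursday, with a ceiling of 63.6%. I side with this view. For the asked time the forecast gives 45% (37% to 54%) for Wednesday's and 58% (46% to 71%) for Thursday's, so it rises, on the ground that “the carrier is trapped by reagent in competition with termination”.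

The simulation gives 44.7% for Wednesday's and 59.0% for Thursday's: it rises, by 14 percentage points.

    initiator → 2 initiating radical (k = 0.137 /min)
    starting material + initiating radical → capped initiator + first chain carrier (k = 22400 /M/s)
    reagent + first chain carrier → target + second chain carrier (k = 50900 /M/min)
    starting material + second chain carrier → by-product + first chain carrier (k = 1.96 × 10⁵ /M/min)
    first chain carrier → ended carrier (k = 685 /min)
    2 first chain carrier → ended chains (k = 1.50 × 10⁶ /M/s)
    reagent + by-product ⇌ idle adduct, settled at all times (K = 50.0 /M)
    starting material + protic impurity → quenched substrate (k = 74.6 /M/min)
    starting material + target → side product (k = 13.2 /M/min)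

The excess view keeps its region: quenched substrate stands at 10.0% in Wednesday's and 10.0% in Thursday's, and reagent left of its charge is 91% and 90%. Thursday's flask, left until 250 min, reaches 63.8% against the ceiling of 63.6%. A neighbour like Thursday's but with 0.24 mM of initiator keeps ν = 6.20, so its ceiling is 42.1%. That flask gives 40.9% at 25.0 min.

(Readings and results are calculated from invented constants; scatter was added.)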